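The south-east run at 29 °C and the south run at 38 °C took up gas at a similar pace: by 5.00 h the south-east run had taken 0.0241 M h⁻¹ and the south run 0.0264 M h⁻¹, counting one gas per target and one per side product. So take gas steps as the clock and ask what the side step costs per tick.

all flasks: gas phase 73 mM (held)

| run | starting material | temperature | remark | time |
|---|---|---|---|---|
| south-east | 0.21 M | 29 °C | run made earlier |  |
| south | 0.33 M | 38 °C | run made earlier |  |
| Sunday's | 0.15 M | 41 °C |  | 30 h |
| Thursday's | 0.15 M | 25 °C |  | 30 h |
| Wednesday's | 0.15 M | 33 °C |  | 30 h |

| run | time / h | target / % | starting material / % | side product / % |
|---|---|---|---|---|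
| south-east | 3.00 | 14 | 52 | 28 |
| south-east | 5.00 | 36 | 22 | 43 |
| south-east | 10.0 | 52 | 0 | 49 |
| south-east | 20.0 | 50 | 3 | 50 |
| south-east | 40.0 | 56 | 0 | 49 |
| south | 1.50 | 4 | 83 | 16 |
| south | 5.00 | 9 | 28 | 62 |
| south | 8.00 | 19 | 2 | 81 |
| south | 12.0 | 18 | 1 | 79 |
| south | 20.0 | 17 | 4 | 82 |

(scatter of a reading: 2 percentage points)

- percent here means starting material units held: one side product counts as two
- what is said of target includes crystals
- crystals is a solid; its amount is given per volume of the solution
- at the start none of the gas is dissolved
- steps under discussion: gas phase <-> dissolved gas; starting material + dissolved gas -> target; starting material + target -> side product; crystals <-> target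

* which of these there is most of at the end, counted by the starting material in it, Sunday's (starting material / target / side product)
* which of these there is most of at the end, counted by the starting material in it, Thursday's (starting material / target / side product)
* which of these there is most of at the end, counted by the starting material in it, Wednesday's (starting material / target / side product)
* amount of the one of these that there is most of at the end, in percent of the starting material charged, Sunday's
* amount of the one of these that there is most of at the end, in percent of the starting material charged, Thursday's
* amount of the one of these that there is most of at the end, in percent of the starting material charged, Wednesday's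

Follow the starting material left, a, and not the product made. Dividing side steps by gas steps, then by the mean a of a window, gives

south-east, 3.00 h to 5.00 h: 3.27 M⁻¹

south, 5.00 h to 8.00 h: 9.84 M⁻¹

Call this reading q, side steps per gas step per molar of starting material left, a selectivity factor. Each gas step removes 1 + qa of starting material, so with q steady and Q = q times the charge, the target share at the end is

p = 2 ln(1 + Q)/Q − 1

On its own charge the south-east q gives 52.2%, and that run's last reading is 56%.

Now bracket Wednesday's. It is warmer than the south-east run, so the ceiling is

p < 62.7%

It is cooler than the south run, so the south q gives a floor of 22.8%. The geometric mean of the two q tightens that: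

p > 44.7%

This floor is low by the climb of dissolved target from none. My bracket holds the even split between target and side product, so it leaves the call for Wednesday's open.

The forecast, inside the bracket, says target at 55% for Wednesday's, “though this is close”, target at 67% for Thursday's and side product at 60% for Sunday's.

The flasks give target at 52.9% for Wednesday's, target at 69.3% for Thursday's and side product at 63.4% for Sunday's.

    gas phase ⇌ dissolved gas, rate k1*(csat - [dissolved gas]) (kL = 1.01 × 10⁻⁴ s⁻¹)
    starting material + dissolved gas → target (k = 0.00943 M⁻¹ s⁻¹, Ea = 70.0 kJ mol⁻¹)
    starting material + target → side product (k = 5.76 × 10⁻⁴ M⁻¹ s⁻¹, Ea = 70.0 kJ mol⁻¹)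
    crystals ⇌ target, rate k4*(cs4 - [target]) while solid is left; crystals form when [target] > cs4 (solubility = 33.0 mM, k = 0.0184 s⁻¹)
    (constants at 25 °C)

In Wednesday's, gas crossed over and made target while starting material + target made side product, and by 15.0 h starting material stood at 0%, with target 52.9%, crystals 30.9% of it. From then on target stayed put, 52.9% at 300 h. Thursday's is cooler than the south-east run, so 3.27 M⁻¹ turns the old ceiling of 62.7% into its floor, and its target of 69.3% stands above that. Repeated at 50 °C, Thursday's flask ends with side product on top at 75.5%, target 24.5%.

(The readings are simulated from invented constants; noise was put on by code.)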